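## Retrosynthetic overview

1. The five O-methyl ethers come off last. The 6-methoxybenzofuran of pentamethyl ether 14 is cut by an intramolecular Wittig disconnection to the C6 carboxylic acid 9 and a 2-hydroxybenzylphosphonium salt.
2. The benzene ring of the dihydrobenzofuran is traced back, by dehydrogenation, to a cyclohexane-1,3-dione ring. C3a lies between C4–OH and C7a–O1, so it is C2 of a masked 1,3-dione; C6 carries the ester that becomes the benzofuran.
3. Key disconnection: the five-membered ring O1–C2–C3–C3a–C7a is made from the three-membered ring C3a–C3–C2 of a spiro[2.5]octane-4,8-dione by Cloke–Wilson ring expansion. The enabling feature is that C2 carries a 4-oxygenated aryl ring (donor) and C3a is the dione carbon (acceptor), so C3a–C3–C2 is a donor–acceptor cyclopropane that opens only at C3a–C2.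
4. The cyclopropane comes, in the same operation, from a 2-diazo-1,3-dione and commercial (E)-3,4′,5-trimethoxystilbene by enantioselective Rh(II) carbene transfer, which sets C3; C2 follows trans.
5. Ring order: cyclohexanedione (bought) → cyclopropane → dihydrofuran (ring expansion) → benzene ring (aromatisation) → benzofuran (Wittig).

Key step: step 2

Remark: the sense of induction of the chiral rhodium catalyst cannot be fixed in advance; the enantiomer of Rh2(NTTL)4 (from D- or L-tert-leucine) is to be chosen so that (2S,3S)-5 is formed. Locants O1, C2, C3, C3a, C4–C7, C7a are those of the 2,3-dihydro-1-benzofuran core of the target and are used for its precursors as well.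

## Route

Step 1
Reactants: 1 ethyl 3,5-dioxocyclohexane-1-carboxylate
Product: 2 ethyl 4-diazo-3,5-dioxocyclohexane-1-carboxylate
Conditions: p-ABSA, Et3N, MeCN, 0 °C → rt
Reagents that add atoms: 4-acetamidobenzenesulfonyl azide (p-ABSA), CC(=O)Nc1ccc(cc1)S(=O)(=O)N=[N+]=[N-]
Why: Regitz diazo transfer to the doubly activated methylene between the two ketones of a cyclic 1,3-dione is fast under amine base and leaves the ester untouched.

Step 2
Reactants: 2 ethyl 4-diazo-3,5-dioxocyclohexane-1-carboxylate; 3 (E)-3,4′,5-trimethoxystilbene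
Product: 5 ethyl (2S,3S)-3-(3,5-dimethoxyphenyl)-2-(4-methoxyphenyl)-4-oxo-2,3,4,5,6,7-hexahydro-1-benzofuran-6-carboxylate (both C6 epimers), via spirocyclopropane 4 (not isolated)
Conditions: Rh2(NTTL)4 (1 mol%, enantiomer giving the drawn configuration), 3 (3 equiv), PhCF3, 40 °C, slow addition of 2; then TsOH·H2O (10 mol%), rt
Reagents that add atoms: none
Why: Proposed new method: the Rh(II) carbene from 2 adds to the alkene of 3 to give the donor–acceptor spirocyclopropane 4, whose C(spiro)–CH(4-methoxyphenyl) bond heterolyses under acid to a dione enolate/p-methoxybenzyl cation pair that recloses through oxygen, a Cloke–Wilson three-to-five ring expansion driven by release of the cyclopropane strain; the closest known reactions are the Rh(II)-catalysed formal [3+2] annulation of cyclic 2-diazo-1,3-diones with styrenes, the enantioselective Rh(II) tert-leucinate-catalysed cyclopropanation with acceptor/acceptor carbenes and the acid-catalysed ring-opening cyclisation of cyclohexane-1,3-dione 2-spirocyclopropanes, none of which has been shown enantioselectively on a 1,2-diarylethene. The three-membered ring closes by concerted [2+1] carbene addition with retention of the E-alkene geometry, and the five-membered ring by 5-exo-trig capture of the benzylic cation by the enolate oxygen. C3 is set in the cyclopropanation by the chiral carboxylate pocket of the catalyst, which selects the alkene face, and is carried through unchanged because none of its bonds is broken in the ring expansion. C2 is set in the ring closure trans to the C3 aryl group by substrate control and, as the ionisation is reversible under the acid, should end as the more stable trans isomer whatever its configuration in 4. The step needs cleavage of the spiro bond to the carbon that becomes C2 and not to C3, which the para-methoxy donor secures against the two meta-methoxy groups of the other ring, and carbene attack on the alkene and not on the arenes, which conjugation with the anisyl ring and the excess of 3 secure.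

Step 3
Reactants: 5 ethyl (2S,3S)-3-(3,5-dimethoxyphenyl)-2-(4-methoxyphenyl)-4-oxo-2,3,4,5,6,7-hexahydro-1-benzofuran-6-carboxylate
Product: 7 ethyl (2S,3S)-3-(3,5-dimethoxyphenyl)-4-hydroxy-2-(4-methoxyphenyl)-2,3-dihydro-1-benzofuran-6-carboxylate, via α-phenylselanyl ketone 6 (not isolated)
Conditions: LDA, THF, −78 °C; PhSeCl, −78 °C; then 30% H2O2, pyridine, CH2Cl2, 0 °C → rt
Reagents that add atoms: none
Why: Kinetic enolisation α′ to the vinylogous-ester carbonyl (C5), selenenylation and oxidative syn-elimination put a C5–C6 double bond into the ring, and enolisation then gives the phenol; no hydride-abstracting oxidant touches C2–H or C3–H, so both stereocentres are kept and the C6 epimers converge.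

Step 4
Reactants: 7 ethyl (2S,3S)-3-(3,5-dimethoxyphenyl)-4-hydroxy-2-(4-methoxyphenyl)-2,3-dihydro-1-benzofuran-6-carboxylate
Product: 8 ethyl (2S,3S)-3-(3,5-dimethoxyphenyl)-4-methoxy-2-(4-methoxyphenyl)-2,3-dihydro-1-benzofuran-6-carboxylate
Conditions: MeI, K2CO3, DMF, rt
Reagents that add atoms: iodomethane, CI
Why: Williamson etherification of the phenoxide protects the C4 phenol for the acid chloride chemistry of step 7.

Step 5
Reactants: 8 ethyl (2S,3S)-3-(3,5-dimethoxyphenyl)-4-methoxy-2-(4-methoxyphenyl)-2,3-dihydro-1-benzofuran-6-carboxylate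
Product: 9 (2S,3S)-3-(3,5-dimethoxyphenyl)-4-methoxy-2-(4-methoxyphenyl)-2,3-dihydro-1-benzofuran-6-carboxylic acid
Conditions: LiOH·H2O, THF/H2O, 40 °C; then 1 M HCl
Reagents that add atoms: lithium hydroxide, [Li+].[OH-]
Why: Saponification of the ethyl ester; the trans-dihydrobenzofuran has no C–H acidic enough for hydroxide to epimerise.

Step 6
Reactants: 10 2-(hydroxymethyl)-5-methoxyphenol (2-hydroxy-4-methoxybenzyl alcohol)
Product: 11 [(2-hydroxy-4-methoxyphenyl)methyl]triphenylphosphonium bromide
Conditions: PPh3·HBr, MeCN, reflux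
Reagents that add atoms: triphenylphosphine hydrobromide, [Br-].c1ccc(cc1)[PH+](c1ccccc1)c1ccccc1
Why: Under HBr the o-hydroxybenzyl alcohol ionises to an o-quinone-methide-type cation that triphenylphosphine captures, the standard preparation of 2-hydroxybenzylphosphonium salts.

Step 7
Reactants: 9 (2S,3S)-3-(3,5-dimethoxyphenyl)-4-methoxy-2-(4-methoxyphenyl)-2,3-dihydro-1-benzofuran-6-carboxylic acid; 11 [(2-hydroxy-4-methoxyphenyl)methyl]triphenylphosphonium bromide
Product: 14 (2S,3S)-3-(3,5-dimethoxyphenyl)-4-methoxy-6-(6-methoxy-1-benzofuran-2-yl)-2-(4-methoxyphenyl)-2,3-dihydro-1-benzofuran, via acid chloride 12 (not isolated), via ester phosphonium salt 13 (not isolated)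
Conditions: (COCl)2, DMF (cat.), CH2Cl2, 0 °C → rt, evaporation; then 11, Et3N (3.5 equiv), toluene, 110 °C
Reagents that add atoms: none
Why: O-acylation of the phenol of 11 by the acid chloride and deprotonation give an ylide that closes the furan ring by intramolecular Wittig olefination of the ester carbonyl, a standard 2-arylbenzofuran synthesis that places the methoxy group at C6 of the new benzofuran.

Step 8
Reactants: 14 (2S,3S)-3-(3,5-dimethoxyphenyl)-4-methoxy-6-(6-methoxy-1-benzofuran-2-yl)-2-(4-methoxyphenyl)-2,3-dihydro-1-benzofuran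
Product: 15 (2S,3S)-3-(3,5-dihydroxyphenyl)-6-(6-hydroxy-1-benzofuran-2-yl)-2-(4-hydroxyphenyl)-2,3-dihydro-1-benzofuran-4-ol (target)
Conditions: BBr3 (12 equiv), CH2Cl2, −78 °C → rt; then MeOH, H2O
Reagents that add atoms: none
Why: Boron tribromide cleaves all five aryl methyl ethers by Lewis-acid-assisted SN2 demethylation; C3 cannot epimerise, and any reversible opening of the C2–O bond should reclose to the trans isomer, which is the more stable one.

## Compound list

1 | ethyl 3,5-dioxocyclohexane-1-carboxylate | CCOC(=O)C1CC(=O)CC(=O)C1 | starting material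
2 | ethyl 4-diazo-3,5-dioxocyclohexane-1-carboxylate | CCOC(=O)C1CC(=O)C(=[N+]=[N-])C(=O)C1 | intermediate
3 | (E)-3,4′,5-trimethoxystilbene (1,3-dimethoxy-5-[(E)-2-(4-methoxyphenyl)ethenyl]benzene) | COc1ccc(/C=C/c2cc(OC)cc(OC)c2)cc1 | starting material
4 | ethyl (1S,2S)-1-(3,5-dimethoxyphenyl)-2-(4-methoxyphenyl)-4,8-dioxospiro[2.5]octane-6-carboxylate (trans-diaryl; both C6 epimers; not isolated) | CCOC(=O)C1CC(=O)C2(C(=O)C1)[C@H](c1ccc(OC)cc1)[C@H]2c1cc(OC)cc(OC)c1 | intermediate
5 | ethyl (2S,3S)-3-(3,5-dimethoxyphenyl)-2-(4-methoxyphenyl)-4-oxo-2,3,4,5,6,7-hexahydro-1-benzofuran-6-carboxylate (both C6 epimers) | COc1ccc([C@H]2OC3=C(C(=O)CC(C(=O)OCC)C3)[C@@H]2c2cc(OC)cc(OC)c2)cc1 | intermediate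
6 | ethyl (2S,3S)-3-(3,5-dimethoxyphenyl)-2-(4-methoxyphenyl)-4-oxo-5-(phenylselanyl)-2,3,4,5,6,7-hexahydro-1-benzofuran-6-carboxylate (not isolated) | COc1ccc([C@H]2OC3=C(C(=O)C([Se]c4ccccc4)C(C(=O)OCC)C3)[C@@H]2c2cc(OC)cc(OC)c2)cc1 | intermediate
7 | ethyl (2S,3S)-3-(3,5-dimethoxyphenyl)-4-hydroxy-2-(4-methoxyphenyl)-2,3-dihydro-1-benzofuran-6-carboxylate | COc1ccc([C@H]2Oc3cc(C(=O)OCC)cc(O)c3[C@@H]2c2cc(OC)cc(OC)c2)cc1 | intermediate
8 | ethyl (2S,3S)-3-(3,5-dimethoxyphenyl)-4-methoxy-2-(4-methoxyphenyl)-2,3-dihydro-1-benzofuran-6-carboxylate | COc1ccc([C@H]2Oc3cc(C(=O)OCC)cc(OC)c3[C@@H]2c2cc(OC)cc(OC)c2)cc1 | intermediate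
9 | (2S,3S)-3-(3,5-dimethoxyphenyl)-4-methoxy-2-(4-methoxyphenyl)-2,3-dihydro-1-benzofuran-6-carboxylic acid | COc1ccc([C@H]2Oc3cc(C(O)=O)cc(OC)c3[C@@H]2c2cc(OC)cc(OC)c2)cc1 | intermediate
10 | 2-(hydroxymethyl)-5-methoxyphenol (2-hydroxy-4-methoxybenzyl alcohol) | COc1ccc(CO)c(O)c1 | starting material
11 | [(2-hydroxy-4-methoxyphenyl)methyl]triphenylphosphonium bromide | COc1ccc(C[P+](c2ccccc2)(c2ccccc2)c2ccccc2)c(O)c1.[Br-] | intermediate
12 | (2S,3S)-3-(3,5-dimethoxyphenyl)-4-methoxy-2-(4-methoxyphenyl)-2,3-dihydro-1-benzofuran-6-carbonyl chloride (not isolated) | COc1ccc([C@H]2Oc3cc(C(Cl)=O)cc(OC)c3[C@@H]2c2cc(OC)cc(OC)c2)cc1 | intermediate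
13 | {[2-({(2S,3S)-3-(3,5-dimethoxyphenyl)-4-methoxy-2-(4-methoxyphenyl)-2,3-dihydro-1-benzofuran-6-carbonyl}oxy)-4-methoxyphenyl]methyl}triphenylphosphonium bromide (not isolated) | COc1ccc([C@H]2Oc3cc(C(=O)Oc4cc(OC)ccc4C[P+](c4ccccc4)(c4ccccc4)c4ccccc4)cc(OC)c3[C@@H]2c2cc(OC)cc(OC)c2)cc1.[Br-] | intermediate
14 | (2S,3S)-3-(3,5-dimethoxyphenyl)-4-methoxy-6-(6-methoxy-1-benzofuran-2-yl)-2-(4-methoxyphenyl)-2,3-dihydro-1-benzofuran | COc1ccc([C@H]2Oc3cc(-c4cc5ccc(OC)cc5o4)cc(OC)c3[C@@H]2c2cc(OC)cc(OC)c2)cc1 | intermediate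
15 | (2S,3S)-3-(3,5-dihydroxyphenyl)-6-(6-hydroxy-1-benzofuran-2-yl)-2-(4-hydroxyphenyl)-2,3-dihydro-1-benzofuran-4-ol | Oc1ccc([C@H]2Oc3cc(-c4cc5ccc(O)cc5o4)cc(O)c3[C@@H]2c2cc(O)cc(O)c2)cc1 | target

Total step count: 8. Longest linear sequence: 7 (steps 1, 2, 3, 4, 5, 7, 8); step 6 is a one-step side branch that joins in step 7.

## Steps most likely to fail

**Step 2 (Proposed new method).** The chiral catalyst may not differentiate the two faces of the internal 1,2-diarylethene well enough. Carbene transfer to this hindered alkene may also be slower than carbene dimerisation or electrophilic attack on the dimethoxyphenyl ring. The fallback uses known chemistry, keeps the ring expansion, sets out from 1 and 3 and comes back at 7. Dione 1 is converted with PhI(OAc)2/KOH in MeOH into its phenyliodonium ylide F1. Irradiation of F1 with blue LEDs in the presence of 3 (visible-light cyclopropanation of alkenes with iodonium ylides of cyclic 1,3-diones) should give the racemic trans-spirocyclopropane F2. TsOH-catalysed Cloke–Wilson ring expansion of F2 should give the racemic tetrahydrobenzofuranone F3. Aromatisation as in step 3, through the racemic selenide F4, should give the racemic phenol ester F5. F5 is resolved by preparative chromatography on a chiral stationary phase, and the (2S,3S) enantiomer is 7.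

**Step 8.** Lewis-acid ionisation of the p-oxygenated benzylic C2–O bond may compete with demethylation, so that ring-opened and epimeric material accumulates. The fallback sets out from 14 and comes back at 15, and makes the ring opening deliberate. Excess BBr3 at rt followed by hydrolytic work-up converts the ring-opened benzylic bromide into the benzylic alcohol F7; any material that recloses directly is already 15. F7 is then cyclised with catalytic TsOH in MeCN, an acid-catalysed cyclodehydration through the p-quinone methide. The aryl ring that carries the two ortho hydroxyls is symmetric, so either oxygen gives the same product; C3 is untouched and C2 should close trans under thermodynamic control.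

**Step 3.** The peroxide/seleninic acid mixture may oxidise the electron-rich phenol or the benzylic positions, and enolisation at more than one site may lead to unproductive selenenylation. The fallback sets out from 5 and comes back at 7. Enolate trapping (LDA, TMSCl, THF, −78 °C) gives the silyl dienol ether F6. Saegusa–Ito oxidation (Pd(OAc)2, MeCN, rt) puts in the C5–C6 double bond without peroxide, and the dienone tautomerises to 7.

## Further compounds

F1 | step 2 | phenyliodonium ylide of 1 (ethyl 3,5-dioxo-4-(phenyliodonio)cyclohexan-4-ide-1-carboxylate, drawn as the enolate zwitterion) | CCOC(=O)C1CC(=O)C([I+]c2ccccc2)=C([O-])C1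
F2 | step 2 | racemic trans-spirocyclopropane (racemate of 4) | CCOC(=O)C1CC(=O)C2(C(=O)C1)[C@H](c1ccc(OC)cc1)[C@H]2c1cc(OC)cc(OC)c1.CCOC(=O)C1CC(=O)C2(C(=O)C1)[C@@H](c1ccc(OC)cc1)[C@@H]2c1cc(OC)cc(OC)c1
F3 | step 2 | racemic trans-tetrahydrobenzofuranone (racemate of 5) | COc1ccc([C@H]2OC3=C(C(=O)CC(C(=O)OCC)C3)[C@@H]2c2cc(OC)cc(OC)c2)cc1.COc1ccc([C@@H]2OC3=C(C(=O)CC(C(=O)OCC)C3)[C@H]2c2cc(OC)cc(OC)c2)cc1
F4 | step 2 | racemic α-phenylselanyl ketone (racemate of 6) | COc1ccc([C@H]2OC3=C(C(=O)C([Se]c4ccccc4)C(C(=O)OCC)C3)[C@@H]2c2cc(OC)cc(OC)c2)cc1.COc1ccc([C@@H]2OC3=C(C(=O)C([Se]c4ccccc4)C(C(=O)OCC)C3)[C@H]2c2cc(OC)cc(OC)c2)cc1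
F5 | step 2 | racemic trans-phenol ester (racemate of 7) | COc1ccc([C@H]2Oc3cc(C(=O)OCC)cc(O)c3[C@@H]2c2cc(OC)cc(OC)c2)cc1.COc1ccc([C@@H]2Oc3cc(C(=O)OCC)cc(O)c3[C@H]2c2cc(OC)cc(OC)c2)cc1
F6 | step 3 | ethyl (2S,3S)-3-(3,5-dimethoxyphenyl)-2-(4-methoxyphenyl)-4-[(trimethylsilyl)oxy]-2,3,6,7-tetrahydro-1-benzofuran-6-carboxylate | COc1ccc([C@H]2OC3=C(C(O[Si](C)(C)C)=CC(C(=O)OCC)C3)[C@@H]2c2cc(OC)cc(OC)c2)cc1
F7 | step 8 | 2-[(1S)-1-(3,5-dihydroxyphenyl)-2-hydroxy-2-(4-hydroxyphenyl)ethyl]-5-(6-hydroxy-1-benzofuran-2-yl)benzene-1,3-diol (carbinol epimers) | Oc1ccc(C(O)[C@@H](c2cc(O)cc(O)c2)c2c(O)cc(-c3cc4ccc(O)cc4o3)cc2O)cc1
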